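**Strategy.** The upper chroman is disconnected at O1–C2 and C3–C4. Ring A, with its phenolic O1 ortho to the diarylmethine C4, is a masked o-quinone methide, and C2–C3 with its aryl group is an arylacetaldehyde. In one operation a prolinol-ether-catalysed enamine Michael addition to the quinone methide forges C3–C4, and the phenol O1 then closes the pyran ring onto C2 as a hemiacetal, setting the 3,4-trans stereocenters under catalyst control. The precursor is an acyclic o-hydroxybenzhydrol that already carries the lower (S)-isoflavan, itself made by the same enamine chemistry. The lactol hydroxyl and four benzyl ethers are removed at the end.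

Key step: step 8

Remark: 1, 5 and 14 are taken as catalogue chemicals; the anomeric carbon of 8 and 18 and the carbinol carbon of 13 form as mixtures that are erased later, so they carry no descriptor.

**Step 1**
Reactants: 1 5-bromo-2-hydroxy-4-methoxybenzaldehyde
Product: 2 2-(benzyloxy)-5-bromo-4-methoxybenzaldehyde
Conditions: BnBr, K2CO3, DMF, rt
Reagents that add atoms: benzyl bromide BrCc1ccccc1
Why: Williamson etherification of a phenol made more acidic by the ortho-formyl group.

**Step 2**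
Reactants: 2 2-(benzyloxy)-5-bromo-4-methoxybenzaldehyde
Product: 4 2-[2-(benzyloxy)-5-bromo-4-methoxyphenyl]acetaldehyde, via methyl enol ether 3 (not isolated)
Conditions: Ph3P(CH2OMe)Cl, KOtBu, THF, 0 °C → rt; then 2 M aq. HCl, THF, rt
Reagents that add atoms: (methoxymethyl)triphenylphosphonium chloride COC[P+](c1ccccc1)(c1ccccc1)c1ccccc1.[Cl-]; water O
Why: Wittig methoxymethylenation followed by acid hydrolysis of the enol ether is the standard one-carbon homologation of an aryl aldehyde to an arylacetaldehyde, and the aryl bromide and benzyl ether are inert to it.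

**Step 3**
Reactants: 5 4-(benzyloxy)-2-hydroxybenzaldehyde
Product: 6 5-(benzyloxy)-2-(hydroxymethyl)phenol
Conditions: NaBH4, MeOH–THF, 0 °C
Reagents that add atoms: none
Why: Borohydride reduction of the aldehyde gives the electron-rich salicyl alcohol that serves as precursor of the unsubstituted o-quinone methide.

**Step 4**
Reactants: 4 2-[2-(benzyloxy)-5-bromo-4-methoxyphenyl]acetaldehyde; 6 5-(benzyloxy)-2-(hydroxymethyl)phenol
Product: 9 5-(benzyloxy)-2-{(2S)-2-[2-(benzyloxy)-5-bromo-4-methoxyphenyl]-3-hydroxypropyl}phenol, via o-quinone methide 7 (not isolated), via lactol 8 (not isolated)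
Conditions: (S)-α,α-diphenylprolinol trimethylsilyl ether (20 mol %), 4-nitrobenzoic acid (20 mol %), CHCl3, 40 °C, slow addition of 6; then MeOH, NaBH4, 0 °C
Reagents that add atoms: none
Why: Acid-promoted dehydration of 6 gives quinone methide 7, which the (E)-enamine of 4 intercepts (enamine Michael addition/hemiacetalisation); the diphenyl(silyloxy)methyl group of the (S)-catalyst shields one enamine face and should set the stereocenter as S, and immediate borohydride reduction of lactol 8 removes the epimerisable aldehyde.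

**Step 5**
Reactants: 9 5-(benzyloxy)-2-{(2S)-2-[2-(benzyloxy)-5-bromo-4-methoxyphenyl]-3-hydroxypropyl}phenol
Product: 10 (3S)-7-(benzyloxy)-3-[2-(benzyloxy)-5-bromo-4-methoxyphenyl]chroman
Conditions: PPh3, DIAD, THF, 0 °C → rt
Reagents that add atoms: none
Why: Intramolecular Mitsunobu etherification of the phenol onto the primary alcohol closes the lower pyran ring (6-exo-tet) at a CH2 group, so the stereocenter is untouched.

**Step 6**
Reactants: 10 (3S)-7-(benzyloxy)-3-[2-(benzyloxy)-5-bromo-4-methoxyphenyl]chroman; 5 4-(benzyloxy)-2-hydroxybenzaldehyde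
Product: 13 [4-(benzyloxy)-2-hydroxyphenyl]{4-(benzyloxy)-5-[(3S)-7-(benzyloxy)chroman-3-yl]-2-methoxyphenyl}methanol, via aryllithium 11 (not isolated), via sodium phenolate 12 (not isolated)
Conditions: n-BuLi, THF, −78 °C; then 12 (from 5 and NaH, THF, 0 °C), −78 → −20 °C; H2O
Reagents that add atoms: none
Why: Bromine–lithium exchange gives an aryllithium stabilised by the ortho-methoxy group, which undergoes 1,2-addition to the formyl group of the pre-formed phenolate; the carbinol centre forms as a mixture that becomes sp2 in step 8.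

**Step 7**
Reactants: 14 2-(benzyloxy)-4-methoxybenzaldehyde
Product: 16 2-[2-(benzyloxy)-4-methoxyphenyl]acetaldehyde, via methyl enol ether 15 (not isolated)
Conditions: Ph3P(CH2OMe)Cl, KOtBu, THF, 0 °C → rt; then 2 M aq. HCl, THF, rt
Reagents that add atoms: (methoxymethyl)triphenylphosphonium chloride COC[P+](c1ccccc1)(c1ccccc1)c1ccccc1.[Cl-]; water O
Why: The same Wittig methoxymethylenation/enol ether hydrolysis as in step 2 delivers the arylacetaldehyde that becomes C2–C3 of the upper chroman.

**Step 8**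
Reactants: 13 [4-(benzyloxy)-2-hydroxyphenyl]{4-(benzyloxy)-5-[(3S)-7-(benzyloxy)chroman-3-yl]-2-methoxyphenyl}methanol; 16 2-[2-(benzyloxy)-4-methoxyphenyl]acetaldehyde
Product: 18 (3S,4R)-7-(benzyloxy)-3-[2-(benzyloxy)-4-methoxyphenyl]-4-{4-(benzyloxy)-5-[(3S)-7-(benzyloxy)chroman-3-yl]-2-methoxyphenyl}chroman-2-ol, via o-quinone methide 17 (not isolated)
Conditions: (S)-α,α-diphenylprolinol trimethylsilyl ether (20 mol %), PhCO2H (20 mol %), CH2Cl2, 0 °C → rt
Reagents that add atoms: none
Why: PhCO2H dehydrates 13 to the (E)-o-quinone methide 17, whose exocyclic C4 is the only electrophilic carbon because every other phenol is benzylated; the (E)-enamine formed from 16 and the (S)-catalyst adds to C4, the iminium ion is hydrolysed and the liberated phenol O1 adds to the aldehyde carbon C2 to give the hemiacetal. The closest known reaction type is the diarylprolinol-silyl-ether-catalysed Michael addition/hemiacetalisation (formal [4+2] annulation) of aldehydes with o-quinone methides generated in situ, which gives trans-3,4-disubstituted chroman-2-ols. Pyran ring C is closed by 6-exo-trig attack of O1 on the C2 carbonyl group. C3 is controlled by the catalyst, whose diphenyl(silyloxy)methyl group blocks one enamine face (3S by analogy with enamine additions to nitroalkenes), and C4 by the synclinal open transition state of that addition, which corresponds to the 3,4-trans (4R) ring isomer; C2 forms as an anomeric mixture that step 9 erases. The step needs catalyst control to override the distant C3' stereocenter of the lower isoflavan, which is insulated by an arene, and it needs C-attack at C4 to outrun reversible N- or O-trapping of 17. Any cis isomer can still equilibrate at C3 through the open hydroxy aldehyde to the trans-diequatorial lactol.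

**Step 9**
Reactants: 18 (3S,4R)-7-(benzyloxy)-3-[2-(benzyloxy)-4-methoxyphenyl]-4-{4-(benzyloxy)-5-[(3S)-7-(benzyloxy)chroman-3-yl]-2-methoxyphenyl}chroman-2-ol
Product: 19 (3S,4R)-7-(benzyloxy)-3-[2-(benzyloxy)-4-methoxyphenyl]-4-{4-(benzyloxy)-5-[(3S)-7-(benzyloxy)chroman-3-yl]-2-methoxyphenyl}chroman
Conditions: Et3SiH, TFA, CH2Cl2, −20 → 0 °C
Reagents that add atoms: none
Why: Ionic hydrogenation, in which TFA ionises the hemiacetal by loss of the exocyclic hydroxyl to the cyclic aryloxocarbenium ion and Et3SiH reduces it at C2, so the O1–C2 bond and the trans C3/C4 stereocenters (also the thermodynamic arrangement) are kept.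

**Step 10**
Reactants: 19 (3S,4R)-7-(benzyloxy)-3-[2-(benzyloxy)-4-methoxyphenyl]-4-{4-(benzyloxy)-5-[(3S)-7-(benzyloxy)chroman-3-yl]-2-methoxyphenyl}chroman
Product: 20 (3S,4R)-3-(2-hydroxy-4-methoxyphenyl)-4-{4-hydroxy-5-[(3S)-7-hydroxychroman-3-yl]-2-methoxyphenyl}chroman-7-ol
Conditions: H2 (1 atm), 10% Pd/C, EtOAc–MeOH, rt
Reagents that add atoms: none
Why: Hydrogenolysis cleaves the four benzyl aryl ethers, while the chroman C–O bonds are not benzylic and the triaryl-type C4 methine is not cleaved.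

**Compound list**

1 | 5-bromo-2-hydroxy-4-methoxybenzaldehyde | COc1cc(O)c(C=O)cc1Br | starting material
2 | 2-(benzyloxy)-5-bromo-4-methoxybenzaldehyde | COc1cc(OCc2ccccc2)c(C=O)cc1Br | intermediate
3 | 1-(benzyloxy)-4-bromo-5-methoxy-2-(2-methoxyethenyl)benzene (E/Z mixture) | COC=Cc1cc(Br)c(OC)cc1OCc1ccccc1 | intermediate
4 | 2-[2-(benzyloxy)-5-bromo-4-methoxyphenyl]acetaldehyde | COc1cc(OCc2ccccc2)c(CC=O)cc1Br | intermediate
5 | 4-(benzyloxy)-2-hydroxybenzaldehyde | O=Cc1ccc(OCc2ccccc2)cc1O | starting material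
6 | 5-(benzyloxy)-2-(hydroxymethyl)phenol | OCc1ccc(OCc2ccccc2)cc1O | intermediate
7 | 3-(benzyloxy)-6-methylidenecyclohexa-2,4-dien-1-one | C=C1C=CC(OCc2ccccc2)=CC1=O | intermediate
8 | (3S)-7-(benzyloxy)-3-[2-(benzyloxy)-5-bromo-4-methoxyphenyl]chroman-2-ol (both anomers) | COc1cc(OCc2ccccc2)c([C@H]2C(O)Oc3cc(OCc4ccccc4)ccc3C2)cc1Br | intermediate
9 | 5-(benzyloxy)-2-{(2S)-2-[2-(benzyloxy)-5-bromo-4-methoxyphenyl]-3-hydroxypropyl}phenol | COc1cc(OCc2ccccc2)c([C@@H](CO)Cc2ccc(OCc3ccccc3)cc2O)cc1Br | intermediate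
10 | (3S)-7-(benzyloxy)-3-[2-(benzyloxy)-5-bromo-4-methoxyphenyl]chroman | COc1cc(OCc2ccccc2)c([C@H]2COc3cc(OCc4ccccc4)ccc3C2)cc1Br | intermediate
11 | {4-(benzyloxy)-5-[(3S)-7-(benzyloxy)chroman-3-yl]-2-methoxyphenyl}lithium | COc1cc(OCc2ccccc2)c([C@H]2COc3cc(OCc4ccccc4)ccc3C2)cc1[Li] | intermediate
12 | sodium 5-(benzyloxy)-2-formylphenolate | [Na+].[O-]c1cc(OCc2ccccc2)ccc1C=O | intermediate
13 | [4-(benzyloxy)-2-hydroxyphenyl]{4-(benzyloxy)-5-[(3S)-7-(benzyloxy)chroman-3-yl]-2-methoxyphenyl}methanol (both carbinol epimers) | COc1cc(OCc2ccccc2)c([C@H]2COc3cc(OCc4ccccc4)ccc3C2)cc1C(O)c1ccc(OCc2ccccc2)cc1O | intermediate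
14 | 2-(benzyloxy)-4-methoxybenzaldehyde | COc1ccc(C=O)c(OCc2ccccc2)c1 | starting material
15 | 2-(benzyloxy)-4-methoxy-1-(2-methoxyethenyl)benzene (E/Z mixture) | COC=Cc1ccc(OC)cc1OCc1ccccc1 | intermediate
16 | 2-[2-(benzyloxy)-4-methoxyphenyl]acetaldehyde | COc1ccc(CC=O)c(OCc2ccccc2)c1 | intermediate
17 | (6E)-3-(benzyloxy)-6-{4-(benzyloxy)-5-[(3S)-7-(benzyloxy)chroman-3-yl]-2-methoxybenzylidene}cyclohexa-2,4-dien-1-one | COc1cc(OCc2ccccc2)c([C@H]2COc3cc(OCc4ccccc4)ccc3C2)cc1/C=C1/C(=O)C=C(OCc2ccccc2)C=C1 | intermediate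
18 | (3S,4R)-7-(benzyloxy)-3-[2-(benzyloxy)-4-methoxyphenyl]-4-{4-(benzyloxy)-5-[(3S)-7-(benzyloxy)chroman-3-yl]-2-methoxyphenyl}chroman-2-ol (both anomers) | COc1ccc([C@H]2C(O)Oc3cc(OCc4ccccc4)ccc3[C@@H]2c2cc([C@H]3COc4cc(OCc5ccccc5)ccc4C3)c(OCc3ccccc3)cc2OC)c(OCc2ccccc2)c1 | intermediate
19 | (3S,4R)-7-(benzyloxy)-3-[2-(benzyloxy)-4-methoxyphenyl]-4-{4-(benzyloxy)-5-[(3S)-7-(benzyloxy)chroman-3-yl]-2-methoxyphenyl}chroman | COc1ccc([C@H]2COc3cc(OCc4ccccc4)ccc3[C@@H]2c2cc([C@H]3COc4cc(OCc5ccccc5)ccc4C3)c(OCc3ccccc3)cc2OC)c(OCc2ccccc2)c1 | intermediate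
20 | (3S,4R)-3-(2-hydroxy-4-methoxyphenyl)-4-{4-hydroxy-5-[(3S)-7-hydroxychroman-3-yl]-2-methoxyphenyl}chroman-7-ol | COc1ccc([C@H]2COc3cc(O)ccc3[C@@H]2c2cc([C@H]3COc4cc(O)ccc4C3)c(O)cc2OC)c(O)c1 | target

**Step count.** Total: 10 steps. Longest linear sequence: 8 steps (1, 2, 4, 5, 6, 8, 9, 10).

**Steps most likely to fail**

Step 8. Two ortho-substituted aryl groups become vicinal, so facial discrimination at C4 may be poor (the catalyst controls C3 directly but C4 only through the open transition state). Quinone methide 17 may also be lost to self-condensation or to N-alkylation of the catalyst. The fallback sets out from 13 and 16 and comes back at 18, with control moved from the nucleophile to the electrophile. Aldehyde 16 is condensed with benzyl carbamate (TsOH cat., toluene, 4 Å sieves, 80 °C) to benzyl (E)-{2-[2-(benzyloxy)-4-methoxyphenyl]ethenyl}carbamate F1. A BINOL-derived chiral phosphoric acid (TRIP type, 10 mol %, CH2Cl2, 0 °C, enantiomer fixed by screening for 4R) binds both the carbonyl oxygen of quinone methide 17 formed from 13 and the N–H of F1. It should catalyse the known formal [4+2] cycloaddition of enecarbamates with o-hydroxybenzhydrol-derived quinone methides to benzyl {(3S,4R)-7-(benzyloxy)-3-[2-(benzyloxy)-4-methoxyphenyl]-4-{4-(benzyloxy)-5-[(3S)-7-(benzyloxy)chroman-3-yl]-2-methoxyphenyl}chroman-2-yl}carbamate F2, in which O1–C2 is again the ring-closing bond. Hydrolysis of the N,O-aminal (1 M HCl, THF–H2O, rt), with equilibration at C3 through the open aldehyde to the trans isomer, should return lactol 18.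

Step 4. The α-aryl stereocenter may lose enantiopurity by enolisation or renewed enamine formation before the borohydride trap, and the unsubstituted quinone methide 7 may oligomerise faster than the enamine captures it. The fallback sets out from 4 and 5 and comes back at 10, by-passing 6 to 9. Pinnick oxidation of 4 (NaClO2, NaH2PO4, 2-methylbut-2-ene, t-BuOH–H2O) gives 2-[2-(benzyloxy)-5-bromo-4-methoxyphenyl]acetic acid F3. Perkin condensation with 5 (Ac2O, Et3N, 110 °C) gives 7-(benzyloxy)-3-[2-(benzyloxy)-5-bromo-4-methoxyphenyl]-2H-chromen-2-one F4. Reduction with i-Bu2AlH (CH2Cl2, −78 → 0 °C) opens the lactone to 5-(benzyloxy)-2-{(1Z)-2-[2-(benzyloxy)-5-bromo-4-methoxyphenyl]-3-hydroxyprop-1-en-1-yl}phenol F5. Mitsunobu closure (PPh3, DIAD, THF) gives 7-(benzyloxy)-3-[2-(benzyloxy)-5-bromo-4-methoxyphenyl]-2H-chromene F6. Asymmetric hydrogenation of this trisubstituted alkene with [Ir(cod)(tBu-PHOX)][B(C6H3(CF3)2)4] (H2, CH2Cl2; ligand enantiomer chosen for 3S), which tolerates aryl bromides and benzyl ethers, should give 10.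

Step 6. The aryllithium may be protonated instead of adding, because the phenolate is poorly soluble and aggregated at low temperature, and the very electron-rich benzhydrol may ionise during work-up. The fallback sets out from 10 and comes back at 13, with the polarity of the union reversed. Aryllithium 11 (n-BuLi, THF, −78 °C) is formylated with DMF to 4-(benzyloxy)-5-[(3S)-7-(benzyloxy)chroman-3-yl]-2-methoxybenzaldehyde F7. Bromomagnesium 3-(benzyloxy)phenolate F8, made from 3-(benzyloxy)phenol and EtMgBr, then adds through its ortho carbon para to the benzyloxy group to the magnesium-coordinated aldehyde (toluene, rt; ortho-specific hydroxyalkylation of a magnesium phenolate) to give 13 under non-acidic conditions.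

**Further compounds**

F1 | step 8 | benzyl (E)-{2-[2-(benzyloxy)-4-methoxyphenyl]ethenyl}carbamate | COc1ccc(/C=C/NC(=O)OCc2ccccc2)c(OCc2ccccc2)c1
F2 | step 8 | benzyl {(3S,4R)-7-(benzyloxy)-3-[2-(benzyloxy)-4-methoxyphenyl]-4-{4-(benzyloxy)-5-[(3S)-7-(benzyloxy)chroman-3-yl]-2-methoxyphenyl}chroman-2-yl}carbamate | COc1ccc([C@H]2C(NC(=O)OCc3ccccc3)Oc3cc(OCc4ccccc4)ccc3[C@@H]2c2cc([C@H]3COc4cc(OCc5ccccc5)ccc4C3)c(OCc3ccccc3)cc2OC)c(OCc2ccccc2)c1
F3 | step 4 | 2-[2-(benzyloxy)-5-bromo-4-methoxyphenyl]acetic acid | COc1cc(OCc2ccccc2)c(CC(=O)O)cc1Br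
F4 | step 4 | 7-(benzyloxy)-3-[2-(benzyloxy)-5-bromo-4-methoxyphenyl]-2H-chromen-2-one | COc1cc(OCc2ccccc2)c(-c2cc3ccc(OCc4ccccc4)cc3oc2=O)cc1Br
F5 | step 4 | 5-(benzyloxy)-2-{(1Z)-2-[2-(benzyloxy)-5-bromo-4-methoxyphenyl]-3-hydroxyprop-1-en-1-yl}phenol | COc1cc(OCc2ccccc2)c(/C(CO)=C/c2ccc(OCc3ccccc3)cc2O)cc1Br
F6 | step 4 | 7-(benzyloxy)-3-[2-(benzyloxy)-5-bromo-4-methoxyphenyl]-2H-chromene | COc1cc(OCc2ccccc2)c(C2=Cc3ccc(OCc4ccccc4)cc3OC2)cc1Br
F7 | step 6 | 4-(benzyloxy)-5-[(3S)-7-(benzyloxy)chroman-3-yl]-2-methoxybenzaldehyde | COc1cc(OCc2ccccc2)c([C@H]2COc3cc(OCc4ccccc4)ccc3C2)cc1C=O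
F8 | step 6 | bromomagnesium 3-(benzyloxy)phenolate | Br[Mg]Oc1cccc(OCc2ccccc2)c1
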